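**Retrosynthetic overview**
- The strategy rests on ring B (C1'–C6': H on C2' and C6', OH on C3', OMe on C4' and C5'). Its C3'–C6' carbons and the 3'-oxygen are the four carbons and the ring oxygen of 3,4-dimethoxyfuran; C1' and C2' are the two carbons of an alkyne on C2 of the chromone.
- Key disconnection: C1'–C6' and C2'–C3', giving 2-ethynyl-7,8-dimethoxychromone 7 and 3,4-dimethoxyfuran 13 (furan–alkyne Diels–Alder reaction, then opening of the oxygen bridge to the phenol in the same flask).
- Alkyne 7: ring C is closed on the purchased ring A by oxalate Claisen condensation–cyclodehydration of 2-hydroxy-3,4-dimethoxyacetophenone, then CO2Et → CH2OH → CHO → C≡CH.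
- Furan 13: the furan ring comes from dimethyl diglycolate and dimethyl oxalate, followed by O-methylation, saponification and decarboxylation.
- Ring order: ring A bought, ring C in step 1, the furan ring in step 5, ring B last in step 9; the route is convergent and uses no protecting group.

Key step: step 9

Remark: the target is achiral. The only stereocentres in the route are the two bridgehead carbons of the transient cycloadduct 14, which form as a racemate and are erased on aromatization. Dimethyl oxalate is used for the furan so that all its ester groups are methyl.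

**Step 1**
Reactants: 1 2-hydroxy-3,4-dimethoxyacetophenone; 2 diethyl oxalate
Product: 4 ethyl 7,8-dimethoxy-4-oxo-4H-chromene-2-carboxylate, via diketo ester 3 (not isolated)
Conditions: NaOEt (3 equiv), EtOH, reflux; then conc. HCl, EtOH, reflux
Reagents that add atoms: none
Why: Crossed Claisen condensation of the methyl ketone enolate with the non-enolizable oxalate should give the 2,4-dioxobutanoate, and acid-catalysed cyclodehydration through the ortho phenol closes the pyranone ring C, the standard chromone-2-carboxylate synthesis.

**Step 2**
Reactants: 4 ethyl 7,8-dimethoxy-4-oxo-4H-chromene-2-carboxylate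
Product: 5 2-(hydroxymethyl)-7,8-dimethoxy-4H-chromen-4-one
Conditions: NaBH4 (1.5 equiv), MeOH, 0 °C
Reagents that add atoms: none
Why: Chemoselective borohydride reduction: the ester on the electron-poor C2 (α-oxygen, β-carbon of the enone) is strongly activated, whereas the C4 carbonyl is a vinylogous ester and should resist NaBH4 at 0 °C.

**Step 3**
Reactants: 5 2-(hydroxymethyl)-7,8-dimethoxy-4H-chromen-4-one
Product: 6 7,8-dimethoxy-4-oxo-4H-chromene-2-carbaldehyde
Conditions: Dess–Martin periodinane (1.2 equiv), CH2Cl2, rt
Reagents that add atoms: none
Why: Dess–Martin oxidation of a primary allylic-type alcohol stops at the aldehyde under neutral, water-free conditions, which avoids hydrate formation and over-oxidation of the electron-poor 2-formylchromone.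

**Step 4**
Reactants: 6 7,8-dimethoxy-4-oxo-4H-chromene-2-carbaldehyde
Product: 7 2-ethynyl-7,8-dimethoxy-4H-chromen-4-one
Conditions: dimethyl (1-diazo-2-oxopropyl)phosphonate (1.3 equiv), K2CO3 (2 equiv), MeOH, 0 °C to rt
Reagents that add atoms: dimethyl (1-diazo-2-oxopropyl)phosphonate, SMILES CC(=O)C(=[N+]=[N-])P(=O)(OC)OC
Why: Seyferth–Gilbert homologation in the Ohira–Bestmann variant: methanolysis of the acetyl group frees the diazomethylphosphonate anion, which adds to the aldehyde, loses dimethyl phosphate to a diazoalkene and, after loss of N2 and 1,2-hydrogen shift of the alkylidene carbene, should give the terminal alkyne under carbonate base mild enough for the pyranone.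

**Step 5**
Reactants: 8 dimethyl diglycolate; 9 dimethyl oxalate
Product: 10 dimethyl 3,4-dihydroxyfuran-2,5-dicarboxylate
Conditions: NaOMe (2.2 equiv), MeOH, reflux; then aq. HCl
Reagents that add atoms: none
Why: Double Claisen (Hinsberg-type) condensation of the two activated methylene groups of the diglycolate with the two ester groups of the oxalate forms the C2–C3 and C4–C5 bonds, and enolization aromatizes the ring to the 3,4-dihydroxyfuran diester.

**Step 6**
Reactants: 10 dimethyl 3,4-dihydroxyfuran-2,5-dicarboxylate
Product: 11 dimethyl 3,4-dimethoxyfuran-2,5-dicarboxylate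
Conditions: Me2SO4 (2.5 equiv), K2CO3, acetone, reflux
Reagents that add atoms: dimethyl sulfate, SMILES COS(=O)(=O)OC
Why: Williamson O-methylation of the two acidic enolic hydroxyls; the hard electrophile dimethyl sulfate favours O- over C-alkylation of this β-keto-ester-type enol.

**Step 7**
Reactants: 11 dimethyl 3,4-dimethoxyfuran-2,5-dicarboxylate
Product: 12 3,4-dimethoxyfuran-2,5-dicarboxylic acid
Conditions: NaOH, H2O–MeOH, reflux; then aq. HCl, 0 °C
Reagents that add atoms: sodium hydroxide, SMILES [Na+].[OH-]
Why: Saponification of both methyl esters by acyl–oxygen cleavage, followed by acidification, should precipitate the diacid.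

**Step 8**
Reactants: 12 3,4-dimethoxyfuran-2,5-dicarboxylic acid
Product: 13 3,4-dimethoxyfuran
Conditions: Cu powder, quinoline, 200 °C, product distilled out under N2
Reagents that add atoms: none
Why: Copper-mediated thermal protodecarboxylation of furan-2-carboxylic acids in quinoline, with the volatile, acid-sensitive furan removed by distillation as it forms.

**Step 9**
Reactants: 7 2-ethynyl-7,8-dimethoxy-4H-chromen-4-one; 13 3,4-dimethoxyfuran
Product: 15 3'-hydroxy-4',5',7,8-tetramethoxyflavone, via oxanorbornadiene cycloadduct 14 (not isolated)
Conditions: ZnI2 (1.0 equiv), 3,4-dimethoxyfuran in excess (3 equiv), CH2Cl2, 4 Å MS, 0 °C to rt; aq. NH4Cl work-up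
Reagents that add atoms: none
Why: Proposed new method: ZnI2 bound to the C4 carbonyl gives ring C benzopyrylium character, so the ethynyl group of 7 behaves as a vinylogous ynone and the electron-rich diene 13 adds across it in a normal-demand (4+2) cycloaddition, concerted but asynchronous or stepwise through attack of a furan α-carbon on the alkyne terminus and collapse of the resulting allenyl zinc enolate onto the oxocarbenium carbon, forming C2'–C3' and C1'–C6'. The closest known reaction type is the Lewis-acid-promoted Diels–Alder reaction of furans with propiolates and ynones, whose 7-oxanorbornadiene adducts isomerize to phenols under the same acid; an alkyne activated only through the C2=C3 bond of a chromone has not been used in this way. Ring B is closed by this intermolecular cycloaddition as the carbocycle of 14 (four carbons from the furan, two from the alkyne); the two bridgehead stereocentres of 14 form as a racemate without any control and both are destroyed on aromatization, so the product has no stereocentre. Zinc-assisted heterolysis of the C6'–O bridge bond should then give a cyclohexadienyl cation with charge on C2', C4' and C6', stabilized by the 4'-methoxy group, and loss of the C3' proton (or a 1,2-hydride shift followed by enolization, which leads to the same place) leaves the oxygen on C3' as the free phenol. The step needs site selectivity in this bridge opening, and the substrate secures it because the alternative C3'–O heterolysis would put charge on C1', the carbon that carries the zinc-bound, electron-poor chromonyl group, the same bias that favours a hydroxyl meta to the acceptor when acceptor-substituted 7-oxanorbornadienes open. No regiochemistry arises in the cycloaddition because 13 is symmetrical, and the terminal alkyne should react in preference to the hindered, pyranone-stabilized C2=C3 bond.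

**Compound list**
1 | 2-hydroxy-3,4-dimethoxyacetophenone | COc1ccc(C(C)=O)c(O)c1OC | starting material
2 | diethyl oxalate | CCOC(=O)C(=O)OCC | starting material
3 | ethyl 4-(2-hydroxy-3,4-dimethoxyphenyl)-2,4-dioxobutanoate (diketo ester) | CCOC(=O)C(=O)CC(=O)c1ccc(OC)c(OC)c1O | intermediate (not isolated)
4 | ethyl 7,8-dimethoxy-4-oxo-4H-chromene-2-carboxylate | CCOC(=O)c1cc(=O)c2ccc(OC)c(OC)c2o1 | intermediate
5 | 2-(hydroxymethyl)-7,8-dimethoxy-4H-chromen-4-one | OCc1cc(=O)c2ccc(OC)c(OC)c2o1 | intermediate
6 | 7,8-dimethoxy-4-oxo-4H-chromene-2-carbaldehyde | O=Cc1cc(=O)c2ccc(OC)c(OC)c2o1 | intermediate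
7 | 2-ethynyl-7,8-dimethoxy-4H-chromen-4-one | C#Cc1cc(=O)c2ccc(OC)c(OC)c2o1 | intermediate
8 | dimethyl diglycolate | COC(=O)COCC(=O)OC | starting material
9 | dimethyl oxalate | COC(=O)C(=O)OC | starting material
10 | dimethyl 3,4-dihydroxyfuran-2,5-dicarboxylate | COC(=O)c1oc(C(=O)OC)c(O)c1O | intermediate
11 | dimethyl 3,4-dimethoxyfuran-2,5-dicarboxylate | COC(=O)c1oc(C(=O)OC)c(OC)c1OC | intermediate
12 | 3,4-dimethoxyfuran-2,5-dicarboxylic acid | OC(=O)c1oc(C(O)=O)c(OC)c1OC | intermediate
13 | 3,4-dimethoxyfuran | COc1cocc1OC | intermediate
14 | 2-(5,6-dimethoxy-7-oxabicyclo[2.2.1]hepta-2,5-dien-2-yl)-7,8-dimethoxy-4H-chromen-4-one (racemic; one enantiomer drawn) | COC1=C(OC)[C@@H]2O[C@H]1C=C2c3cc(=O)c4ccc(OC)c(OC)c4o3 | intermediate (not isolated)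
15 | 3'-hydroxy-4',5',7,8-tetramethoxyflavone | COc1cc(-c2cc(=O)c3ccc(OC)c(OC)c3o2)cc(O)c1OC | target

**Step count**
Total: 9 steps (steps 1–4 to alkyne 7, steps 5–8 to furan 13, step 9 joins them). Longest linear sequence: 5 steps.

**Steps most likely to fail**

Step 9 (proposed new method). The alkyne may be too weakly activated, so that the furan attacks the alkyne terminus as a nucleophile and loses a proton instead of closing the ring. The furan may also decompose under the Lewis acid, or the oxygen bridge may open at the wrong C–O bond and place the hydroxyl on C2'. The fallback uses the classical chalcone route, sets out from compound 1 and comes back at compound 15. Commercial 3-hydroxy-4,5-dimethoxybenzaldehyde F1 would be benzylated (BnBr, K2CO3, DMF) to 3-(benzyloxy)-4,5-dimethoxybenzaldehyde F2. Claisen–Schmidt condensation of F2 with 1 (KOH, EtOH, rt) should give (E)-3-[3-(benzyloxy)-4,5-dimethoxyphenyl]-1-(2-hydroxy-3,4-dimethoxyphenyl)prop-2-en-1-one F3. Oxidative cyclization of F3 with catalytic I2 in DMSO at 130 °C should give 3'-(benzyloxy)-4',5',7,8-tetramethoxyflavone F4, and hydrogenolysis (H2, Pd/C, EtOAc–MeOH, rt) would release 15.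

Step 4. Methoxide may add in conjugate fashion to the ynenone product or open the pyranone ring during the homologation. The fallback avoids alkoxide altogether, sets out from compound 6 and comes back at compound 7. Dibromoolefination (CBr4, PPh3, CH2Cl2, 0 °C) should give 2-(2,2-dibromovinyl)-7,8-dimethoxy-4H-chromen-4-one F5. Hydrodebromination catalysed by Pd(PPh3)4 with Bu3SnH (toluene, rt) removes the bromine trans to the chromonyl group and should give (Z)-2-(2-bromovinyl)-7,8-dimethoxy-4H-chromen-4-one F6. Anti-elimination of HBr with DBU (DMSO, rt) would then give 7.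

Step 2. Hydride may add to the C2=C3 bond or the C4 carbonyl of the pyranone and lower the chemoselectivity. The fallback reaches the aldehyde without any hydride step, sets out from compound 1 and comes back at compound 6, bypassing steps 1–3. Claisen condensation of 1 with ethyl acetate (NaH, THF, reflux) should give 1-(2-hydroxy-3,4-dimethoxyphenyl)butane-1,3-dione F7. Acid cyclodehydration (conc. HCl, AcOH, reflux) would give 7,8-dimethoxy-2-methyl-4H-chromen-4-one F8, and Riley oxidation of the activated methyl group (SeO2, dioxane, reflux) should give 6.

**Further compounds**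
F1 | step 9 | 3-hydroxy-4,5-dimethoxybenzaldehyde | COc1cc(C=O)cc(O)c1OC
F2 | step 9 | 3-(benzyloxy)-4,5-dimethoxybenzaldehyde | COc1cc(C=O)cc(OCc2ccccc2)c1OC
F3 | step 9 | (E)-3-[3-(benzyloxy)-4,5-dimethoxyphenyl]-1-(2-hydroxy-3,4-dimethoxyphenyl)prop-2-en-1-one | COc1ccc(C(=O)/C=C/c2cc(OC)c(OC)c(OCc3ccccc3)c2)c(O)c1OC
F4 | step 9 | 3'-(benzyloxy)-4',5',7,8-tetramethoxyflavone | COc1cc(-c2cc(=O)c3ccc(OC)c(OC)c3o2)cc(OCc2ccccc2)c1OC
F5 | step 4 | 2-(2,2-dibromovinyl)-7,8-dimethoxy-4H-chromen-4-one | COc1ccc2c(=O)cc(C=C(Br)Br)oc2c1OC
F6 | step 4 | (Z)-2-(2-bromovinyl)-7,8-dimethoxy-4H-chromen-4-one | COc1ccc2c(=O)cc(/C=C\Br)oc2c1OC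
F7 | step 2 | 1-(2-hydroxy-3,4-dimethoxyphenyl)butane-1,3-dione | COc1ccc(C(=O)CC(C)=O)c(O)c1OC
F8 | step 2 | 7,8-dimethoxy-2-methyl-4H-chromen-4-one | COc1ccc2c(=O)cc(C)oc2c1OC
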